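**Retrosynthetic overview**
- Peruvinide A is cut through ring A bonds C1–C2 and C5–C6. Ring A is a 2-hydroxy-4-methoxy-6-propylbenzoate (C1 carboxyl, C2 OH, C4 OMe, C6 propyl), the pattern a 1,1,3-trioxygenated butadiene leaves on a 2-ynoate, so the doubly ortho-flanked aryl ester C(=O)–O bond can be made while the acyl group is still a linear alkynoate.
- This gives the ring-B aryl hex-2-ynoate and the Brassard diene, joined by a Diels–Alder benzannulation.
- The aryl ynoate comes from hex-2-ynoic acid and atraric acid (acylation of the unchelated 4-OH); the diene comes from methyl (E)-3-methoxybut-2-enoate (γ-deprotonation, O-silylation).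
- Ring order: ring B is bought intact; ring A is the only ring formed, in the last step.

Key step: step 3

Remark: the target has no stereocentre and no stereogenic axis, so no absolute configuration has to be set.
Remark: the diene is drawn as its 1Z isomer; the C1 geometry is of no consequence because C1 becomes an aromatic carbon.
Remark: the chelated ring-B phenol of the dienophile is silylated in the flask before the diene is added, so that it cannot protonate the ketene acetal.

**Route**

Step 1
Reactants: 1 hex-2-ynoic acid; 2 methyl 2,4-dihydroxy-3,6-dimethylbenzoate (atraric acid)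
Product: 4 methyl 4-(hex-2-ynoyloxy)-2-hydroxy-3,6-dimethylbenzoate, via O-acylisourea 3 (not isolated)
Conditions: DCC, DMAP (cat.), CH2Cl2, 0 °C to rt
Reagents that add atoms: none
Why: Steglich esterification, in which DCC turns 1 into O-acylisourea 3 and DMAP relays the acyl group to the 4-OH of 2, the only phenol that is not tied up in a hydrogen bond to the ester carbonyl and not flanked on both sides, while the low temperature and the catalytic DMAP loading should hold back conjugate addition to the ynoate; no stereocentre is formed.

Step 2
Reactants: 5 methyl (E)-3-methoxybut-2-enoate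
Product: 7 1,3-dimethoxy-1-(trimethylsilyloxy)buta-1,3-diene (Brassard diene), via lithium dienolate 6 (not isolated)
Conditions: LDA (commercial solution), THF, −78 °C; then TMSCl, −78 °C to rt; pentane, filtration, bulb-to-bulb distillation
Reagents that add atoms: chlorotrimethylsilane, C[Si](C)(C)Cl
Why: Kinetic γ-deprotonation of the vinylogous carbonate by LDA gives the extended enolate 6, which the hard silyl chloride traps on oxygen (silyl ketene acetal formation), the standard preparation of this diene; no stereocentre is formed.

Step 3
Reactants: 4 methyl 4-(hex-2-ynoyloxy)-2-hydroxy-3,6-dimethylbenzoate; 7 1,3-dimethoxy-1-(trimethylsilyloxy)buta-1,3-diene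
Product: 11 peruvinide A (methyl 2-hydroxy-4-[(2-hydroxy-4-methoxy-6-propylbenzoyl)oxy]-3,6-dimethylbenzoate), via aryl silyl ether 8 (not isolated), via cyclohexadiene cycloadduct 9 (not isolated), via bis-silyl ether 10 (not isolated)
Conditions: N,O-bis(trimethylsilyl)acetamide (BSA), toluene, 60 °C; then 7 (3 equiv), 120 °C, sealed tube; then 1 M HCl, THF, rt
Reagents that add atoms: none
Why: BSA first masks the only acidic proton as silyl ether 8, and 8 and diene 7 then undergo a thermal normal-electron-demand Diels–Alder reaction, asynchronous and concerted, in which the CH2 terminus of 7 bonds first to the propyl-bearing β-carbon of the ynoate (ring A C5–C6) and the ketene-acetal carbon then bonds to the α-carbon (ring A C1–C2). Ring A is closed as a six-membered carbocycle by this intermolecular [4+2] cycloaddition to give cyclohexa-1,4-diene 9, whose mixed methyl silyl ketal should expel methanol by 1,4-elimination, driven by aromatisation, to give 10; dilute acid completes any unfinished elimination and cleaves both Si–O bonds to give 11. The closest known reaction type is the benzannulation of Brassard- and Chan-type 1,1,3-trioxygenated dienes with acetylenic esters, β-alkyl ynoates included at 120–140 °C, which gives resorcylate esters. No stereocentre remains in 11, since the ketal carbon of 9 forms as a racemate and becomes planar on aromatisation. The step needs regioselectivity, which the matched polarisation secures (largest HOMO coefficient at the diene CH2, largest LUMO coefficient at the ynoate β-carbon, the aryl ester lowering the LUMO more than an alkyl ester would). It also needs the ketal to lose methanol and not silanol, which the lability of the O–Si bond and the usual behaviour of this diene class support, and excess BSA should trap the released methanol so that it cannot cleave the aryl ester.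

**Compound list**
1 | hex-2-ynoic acid | CCCC#CC(=O)O | starting material
2 | methyl 2,4-dihydroxy-3,6-dimethylbenzoate (atraric acid) | COC(=O)c1c(C)cc(O)c(C)c1O | starting material
3 | N,N'-dicyclohexyl-O-(hex-2-ynoyl)isourea | CCCC#CC(=O)OC(=NC1CCCCC1)NC1CCCCC1 | intermediate
4 | methyl 4-(hex-2-ynoyloxy)-2-hydroxy-3,6-dimethylbenzoate | CCCC#CC(=O)Oc1cc(C)c(C(=O)OC)c(O)c1C | intermediate
5 | methyl (E)-3-methoxybut-2-enoate | CO/C(C)=C/C(=O)OC | starting material
6 | lithium 1,3-dimethoxybuta-1,3-dien-1-olate | C=C(OC)/C=C(/OC)[O-].[Li+] | intermediate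
7 | (1Z)-1,3-dimethoxy-1-(trimethylsilyloxy)buta-1,3-diene (Brassard diene) | C=C(OC)/C=C(/OC)O[Si](C)(C)C | intermediate
8 | methyl 4-(hex-2-ynoyloxy)-3,6-dimethyl-2-(trimethylsilyloxy)benzoate | CCCC#CC(=O)Oc1cc(C)c(C(=O)OC)c(O[Si](C)(C)C)c1C | intermediate
9 | methyl 4-{[4,6-dimethoxy-2-propyl-6-(trimethylsilyloxy)cyclohexa-1,4-diene-1-carbonyl]oxy}-3,6-dimethyl-2-(trimethylsilyloxy)benzoate (racemic at the ketal carbon) | CCCC1=C(C(=O)Oc2cc(C)c(C(=O)OC)c(O[Si](C)(C)C)c2C)C(OC)(O[Si](C)(C)C)C=C(OC)C1 | intermediate
10 | methyl 4-{[4-methoxy-2-propyl-6-(trimethylsilyloxy)benzoyl]oxy}-3,6-dimethyl-2-(trimethylsilyloxy)benzoate | CCCc1cc(OC)cc(O[Si](C)(C)C)c1C(=O)Oc1cc(C)c(C(=O)OC)c(O[Si](C)(C)C)c1C | intermediate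
11 | peruvinide A, methyl 2-hydroxy-4-[(2-hydroxy-4-methoxy-6-propylbenzoyl)oxy]-3,6-dimethylbenzoate | CCCc1cc(OC)cc(O)c1C(=O)Oc1cc(C)c(C(=O)OC)c(O)c1C | target

**Totals**
Total step count: 3
Longest linear sequence: 2 steps (step 1 then step 3, or step 2 then step 3)

**Steps most likely to fail**

1. Step 3. The β-propyl ynoate may add so slowly that the ketene acetal is lost to thermal decomposition or protodesilylation first; the ketal of the adduct may lose silanol instead of methanol and leave a methyl ether at C2; or released methanol may cleave the activated aryl ester. The fallback is the classical depside assembly; it sets out from 2 and returns to the route at 11.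
   - Purchased 5-propylbenzene-1,3-diol F1 is formylated under Vilsmeier–Haack conditions (POCl3, DMF, then aqueous hydrolysis) next to the propyl group to give 2,4-dihydroxy-6-propylbenzaldehyde F2.
   - The unchelated 4-OH is methylated selectively (MeI, K2CO3, acetone) to give 2-hydroxy-4-methoxy-6-propylbenzaldehyde F3.
   - Chlorite oxidation (NaClO2, sulfamic acid, aqueous dioxane) should give 2-hydroxy-4-methoxy-6-propylbenzoic acid F4.
   - F4 is activated with trifluoroacetic anhydride in toluene as 2-hydroxy-4-methoxy-6-propylbenzoic trifluoroacetic anhydride F5 and condensed in the same flask with the 4-OH of 2 to give 11.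

2. Step 2. α-Deprotonation or addition of the amide to the ester may compete with γ-deprotonation, silylation may occur on carbon, and the ketene acetal may hydrolyse during isolation. The fallback uses a bis-silyl diene made by two routine silylations and installs the methyl ether last; it sets out from 4 and returns to the route at 11.
   - Purchased methyl acetoacetate F6 is O-silylated (TMSCl, Et3N) to methyl 3-(trimethylsilyloxy)but-2-enoate F7, which is deprotonated with LDA and silylated again to give 1-methoxy-1,3-bis(trimethylsilyloxy)buta-1,3-diene F8.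
   - Under the conditions of step 3, 4 (as its silyl ether 8) and F8 should give the cyclohexa-1,4-diene cycloadduct F9, then by loss of methanol the aromatic tris-silyl ether F10, and on acidic work-up methyl 4-[(2,4-dihydroxy-6-propylbenzoyl)oxy]-2-hydroxy-3,6-dimethylbenzoate F11.
   - The only unchelated phenol of F11, the ring-A 4-OH, is methylated (MeI, 1 equiv, K2CO3, acetone, rt) to give 11.

3. Step 1. The phenol or DMAP may add in conjugate fashion to the carbodiimide-activated ynoate, and the O-acylisourea may rearrange to an unreactive N-acylurea before acyl transfer. The fallback is a two-stage acylation through an isolated acyl chloride with no nucleophilic catalyst; it sets out from 1 and returns to the route at 4.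
   - 1 is converted with oxalyl chloride and catalytic DMF in CH2Cl2 into hex-2-ynoyl chloride F12.
   - F12 is freed of volatiles and added at −20 °C to 2 and 2,6-lutidine in CH2Cl2 to give 4.

**Further compounds**
F1 | step 3 | 5-propylbenzene-1,3-diol (purchased) | CCCc1cc(O)cc(O)c1
F2 | step 3 | 2,4-dihydroxy-6-propylbenzaldehyde | CCCc1cc(O)cc(O)c1C=O
F3 | step 3 | 2-hydroxy-4-methoxy-6-propylbenzaldehyde | CCCc1cc(OC)cc(O)c1C=O
F4 | step 3 | 2-hydroxy-4-methoxy-6-propylbenzoic acid | CCCc1cc(OC)cc(O)c1C(=O)O
F5 | step 3 | 2-hydroxy-4-methoxy-6-propylbenzoic trifluoroacetic anhydride | CCCc1cc(OC)cc(O)c1C(=O)OC(=O)C(F)(F)F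
F6 | step 2 | methyl acetoacetate (purchased) | COC(=O)CC(C)=O
F7 | step 2 | methyl 3-(trimethylsilyloxy)but-2-enoate | COC(=O)C=C(C)O[Si](C)(C)C
F8 | step 2 | 1-methoxy-1,3-bis(trimethylsilyloxy)buta-1,3-diene | C=C(O[Si](C)(C)C)C=C(OC)O[Si](C)(C)C
F9 | step 2 | methyl 4-{[6-methoxy-2-propyl-4,6-bis(trimethylsilyloxy)cyclohexa-1,4-diene-1-carbonyl]oxy}-3,6-dimethyl-2-(trimethylsilyloxy)benzoate | CCCC1=C(C(=O)Oc2cc(C)c(C(=O)OC)c(O[Si](C)(C)C)c2C)C(OC)(O[Si](C)(C)C)C=C(O[Si](C)(C)C)C1
F10 | step 2 | methyl 4-{[2-propyl-4,6-bis(trimethylsilyloxy)benzoyl]oxy}-3,6-dimethyl-2-(trimethylsilyloxy)benzoate | CCCc1cc(O[Si](C)(C)C)cc(O[Si](C)(C)C)c1C(=O)Oc1cc(C)c(C(=O)OC)c(O[Si](C)(C)C)c1C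
F11 | step 2 | methyl 4-[(2,4-dihydroxy-6-propylbenzoyl)oxy]-2-hydroxy-3,6-dimethylbenzoate | CCCc1cc(O)cc(O)c1C(=O)Oc1cc(C)c(C(=O)OC)c(O)c1C
F12 | step 1 | hex-2-ynoyl chloride | CCCC#CC(Cl)=O
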